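The route rests on disconnecting the C3–C3a bond of the bicyclic core (1-benzofuran-2-one numbering, spelled out below) by a chelate-enolate Claisen rearrangement. The contiguous array O–C7, C7a, C3a–C3 on the carbocycle is the footprint of an allylic ester transposition. An N-Boc-alaninate on the C7 oxygen of a C7a=C3a cyclohexenol, made from (S)-carvone, should pass C3 to C3a suprafacially, create both stereocentres in one operation and leave a C7=C7a alkene on the two carbons that must carry oxygen. Epoxidation then closes the lactone ring at C7a, the relay carbinols become the ring carbonyls, and the sorbyl and fumaroyl groups are attached last.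

Key step: step 6

Remark on labels: core atoms are numbered as in 1-benzofuran-2-one (O1, C2 lactone carbonyl, C3 nitrogen-bearing carbon, C3a ring-fusion CH, C4 sorbyl-bearing carbon, C5 ring ketone, C6 methyl-bearing carbon, C7 enol C–OH, C7a oxygen-bearing ring-fusion carbon). The same labels are used for the carvone-derived precursors: the carvone carbonyl carbon is C7, its methyl-bearing carbon C7a, its vinylic CH C3a, and its stereocentre C5.
Assumption: compounds 17–26 are written as the enol tautomers of their SMILES; the tautomer drawn does not affect the chemistry.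

Step 1
Reactants: 1 (S)-(+)-carvone
Product: 4 (S)-5-acetoxy-2-methylcyclohex-2-en-1-one, via methoxy hydroperoxide 2 (not isolated), via peracetate 3 (not isolated)
Conditions: O3, CH2Cl2/MeOH (5:1), −78 °C; N2 purge; then Ac2O, Et3N, 4-dimethylaminopyridine (cat.), 0 °C → rt
Reagents that add atoms: ozone, [O-][O+]=O; methanol, CO
Why: Ozone attacks the electron-rich isopropenyl alkene in preference to the deactivated enone, methanol traps the carbonyl oxide as 2, and its peracetate 3 undergoes Criegee rearrangement with migration of the ring carbon to oxygen with retention, so the carvone stereocentre becomes the C5 carbinol centre unchanged.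

Step 2
Reactants: 4 (S)-5-acetoxy-2-methylcyclohex-2-en-1-one
Product: 5 (S)-5-hydroxy-2-methylcyclohex-2-en-1-one
Conditions: HCl (cat., from AcCl), MeOH, 0 °C → rt
Reagents that add atoms: none
Why: Acid-catalysed transesterification cleaves the acetate at the acyl–oxygen bond without touching the stereocentre, and the absence of base avoids E1cB loss of the β-acyloxy group and aromatisation to 2-methylphenol.

Step 3
Reactants: 5 (S)-5-hydroxy-2-methylcyclohex-2-en-1-one
Product: 6 (S)-5-(tert-butyldimethylsilyloxy)-2-methylcyclohex-2-en-1-one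
Conditions: TBSCl, imidazole, DMF, 0 °C → rt
Reagents that add atoms: tert-butyldimethylsilyl chloride, CC(C)(C)[Si](C)(C)Cl
Why: Silyl ether formation with a silyl chloride and imidazole, a base too weak to dehydrate the β-hydroxy enone, gives an ether that should survive the hydride, Mitsunobu and amide-base steps.

Step 4
Reactants: 6 (S)-5-(tert-butyldimethylsilyloxy)-2-methylcyclohex-2-en-1-one
Product: 7 (1S,5S)-5-(tert-butyldimethylsilyloxy)-2-methylcyclohex-2-en-1-ol (hydroxyl cis to the silyloxy group)
Conditions: NaBH4, CeCl3·7H2O, MeOH, −78 °C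
Reagents that add atoms: none
Why: Luche reduction gives 1,2-reduction of the enone, and axial hydride delivery to the half-chair with the silyloxy group pseudoequatorial should give the pseudoequatorial alcohol cis to that group, as carvone gives cis-carveol.

Step 5
Reactants: 7 (1S,5S)-5-(tert-butyldimethylsilyloxy)-2-methylcyclohex-2-en-1-ol; 8 N-Boc-L-alanine
Product: 9 (1R,5S)-5-(tert-butyldimethylsilyloxy)-2-methylcyclohex-2-en-1-yl N-(tert-butoxycarbonyl)-L-alaninate (ester oxygen trans to the silyloxy group)
Conditions: PPh3, diisopropyl azodicarboxylate, THF, 0 °C → rt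
Reagents that add atoms: N-Boc-L-alanine (8), C[C@H](NC(=O)OC(C)(C)C)C(=O)O
Why: Mitsunobu esterification displaces the activated allylic carbinol oxygen by the carboxylate in an SN2 process with inversion, which places the ester oxygen trans to the silyloxy group; the alanine stereocentre does not matter because step 6 planarises it.

Step 6
Reactants: 9 (1R,5S)-5-(tert-butyldimethylsilyloxy)-2-methylcyclohex-2-en-1-yl N-(tert-butoxycarbonyl)-L-alaninate
Product: 11 (2S)-2-[(tert-butoxycarbonyl)amino]-2-[(1S,5R)-5-(tert-butyldimethylsilyloxy)-2-methylcyclohex-2-en-1-yl]propanoic acid, via zinc chelate enolate 10 (not isolated)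
Conditions: LiN(iPr)2 (3 equiv), ZnCl2 (1.2 equiv), THF, −78 °C → rt; cold 1 M HCl work-up
Reagents that add atoms: none
Why: Two equivalents of base remove the carbamate N–H and the alanine α-hydrogen, and ZnCl2 locks the ester enolate as the five-membered N–Zn–O chelate 10, with nitrogen cis to the zinc-bound oxygen and the methyl cis to the allylic oxygen; on warming, 10 undergoes a concerted suprafacial [3,3]-sigmatropic shift in which the C3–C3a bond forms while the C7–O ester bond breaks and the alkene moves from C7a=C3a to C7=C7a. The closest known reaction type is the zinc chelate-enolate Claisen rearrangement (the Kazmaier–Claisen variant of the Ireland–Claisen rearrangement) of N-carbamate amino acid cyclohex-2-enyl esters, alanine esters included, which gives α-quaternary γ,δ-unsaturated amino acids. No ring is closed in this step; the acid and the transposed alkene are only set up for the 5-exo lactonisation of step 7. C3a is controlled by the C7 carbinol centre, because the enolate can reach C3a only across the face that carries the pseudoaxial ester oxygen, while the trans silyloxy group sits pseudoequatorial on the opposite face and stays out of the way. C3 is controlled by the chelate-fixed enolate geometry read through a chair-like six-membered transition state, which turns nitrogen toward C4H2 and the methyl toward the C7a side and so gives the (S) centre of the target. The selectivity needed is therefore chair over boat: the boat would seat the alanine methyl directly above ring C4H2 and eclipse the zinc-bound oxygen with the C7a methyl, contacts that the chair avoids, although the chair places the chelate above the ring, so the preference is an expectation from the mechanism and not an established fact for this doubly methylated case.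

Step 7
Reactants: 11 (2S)-2-[(tert-butoxycarbonyl)amino]-2-[(1S,5R)-5-(tert-butyldimethylsilyloxy)-2-methylcyclohex-2-en-1-yl]propanoic acid
Product: 13 tert-butyl N-[(3S,3aR,5S,7S,7aS)-5-(tert-butyldimethylsilyloxy)-7-hydroxy-3,7a-dimethyl-2-oxooctahydro-1-benzofuran-3-yl]carbamate (cis-fused lactone; C7 hydroxyl trans to the lactone oxygen), via epoxy acid 12 (not isolated)
Conditions: mCPBA, CH2Cl2, 0 °C → rt; camphorsulfonic acid (cat.) if 12 persists
Reagents that add atoms: 3-chloroperbenzoic acid, OOC(=O)c1cccc(Cl)c1
Why: Prilezhaev epoxidation should occur on the alkene face anti to the bulky C3a side chain, and the tethered carboxylic acid then opens epoxide 12 at tertiary C7a with inversion in a 5-exo, trans-diaxial (Fürst–Plattner) mode, which can only give the cis-fused γ-lactone and so sets C7a from C3a.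

Step 8
Reactants: 13 silyl ether hydroxy lactone
Product: 14 tert-butyl N-[(3S,3aR,5S,7S,7aS)-5,7-dihydroxy-3,7a-dimethyl-2-oxooctahydro-1-benzofuran-3-yl]carbamate
Conditions: HF·pyridine, pyridine/THF, 0 °C → rt
Reagents that add atoms: none
Why: Fluoride-driven desilylation under buffered, weakly acidic conditions cleaves the Si–O bond without opening the lactone or removing the Boc group.

Step 9
Reactants: 14 diol lactone
Product: 15 tert-butyl N-[(3S,3aR,7aS)-3,7a-dimethyl-2,5,7-trioxooctahydro-1-benzofuran-3-yl]carbamate (C6 still CH2)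
Conditions: IBX (3 equiv), EtOAc, 75 °C
Reagents that add atoms: none
Why: Hypervalent-iodine oxidation of both secondary alcohols under neutral conditions turns the two relay carbinols into the cyclic 1,3-dione without base-induced elimination at the β-hydroxy ketone stage, and the remaining centres (quaternary C3 and C7a, non-enolisable C3a) cannot epimerise.

Step 10
Reactants: 15 bicyclic lactone 5,7-dione; 16 iodomethane
Product: 17 tert-butyl N-[(3S,3aR,7aS)-7-hydroxy-3,6,7a-trimethyl-2,5-dioxo-2,3,3a,4,5,7a-hexahydro-1-benzofuran-3-yl]carbamate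
Conditions: MeI (1.05 equiv), K2CO3 (1.1 equiv), acetone, rt
Reagents that add atoms: iodomethane (16), CI
Why: C-alkylation of the cyclic 1,3-dione enolate takes place at C6, the only carbon flanked by both carbonyls, and a carbonate base with one equivalent of iodomethane leaves the carbamate N–H and the lactone untouched.

Step 11
Reactants: 17 N-Boc 6-methyl vinylogous acid; 18 (2E,4E)-hexa-2,4-dienal
Product: 20 tert-butyl N-[(3S,3aR,7aS)-7-hydroxy-4-[(2E,4E)-1-hydroxyhexa-2,4-dien-1-yl]-3,6,7a-trimethyl-2,5-dioxo-2,3,3a,4,5,7a-hexahydro-1-benzofuran-3-yl]carbamate (mixture at C4 and the carbinol carbon), via trilithium polyanion 19 (not isolated)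
Conditions: LiN(iPr)2 (3.3 equiv), THF/DMPU, −78 → −40 °C; then 18, −78 °C; AcOH quench at −78 °C
Reagents that add atoms: (2E,4E)-hexa-2,4-dienal (18), C/C=C/C=C/C=O
Why: This is a β-dicarbonyl polyanion aldol addition: after the enol and the carbamate are deprotonated, a third equivalent of amide base removes a proton from C4, the only enolisable α′ carbon because C7a is quaternary, and this most basic terminus adds 1,2 to the dienal, the two new stereocentres being destroyed in step 12.

Step 12
Reactants: 20 aldol adduct
Product: 21 tert-butyl N-[(3S,3aR,7aS)-7-hydroxy-4-[(2E,4E)-1-hydroxyhexa-2,4-dien-1-ylidene]-3,6,7a-trimethyl-2,5-dioxo-2,3,3a,4,5,7a-hexahydro-1-benzofuran-3-yl]carbamate (N-Boc sorbyl triketone)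
Conditions: MnO2 (activated, excess), CH2Cl2, rt
Reagents that add atoms: none
Why: Allylic alcohol oxidation with activated MnO2 is selective for the doubly allylic carbinol, and the resulting β-triketone should settle as the chelated exocyclic enol drawn for 21.

Step 13
Reactants: 21 N-Boc sorbyl triketone
Product: 22 ammonium trifluoroacetate of the C3 amine (target with NH3+ in place of the fumaroylamino group)
Conditions: CF3CO2H/CH2Cl2 (1:4), 0 °C → rt; evaporation
Reagents that add atoms: trifluoroacetic acid, OC(=O)C(F)(F)F
Why: Acidolysis of the tert-butyl carbamate through the tert-butyl cation and decarboxylation frees the amine, which is kept as its non-nucleophilic ammonium salt so that it cannot condense with the neighbouring triketone.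

Step 14
Reactants: 22 ammonium trifluoroacetate; 23 fumaric acid mono-tert-butyl ester
Product: 25 sorbicillactone A tert-butyl ester, via acid chloride 24 (not isolated)
Conditions: 23, 1-chloro-N,N,2-trimethylprop-1-en-1-amine, CH2Cl2, 0 °C; then 22, 2,6-lutidine, CH2Cl2, −20 °C → rt; MeOH quench
Reagents that add atoms: fumaric acid mono-tert-butyl ester (23), OC(=O)/C=C/C(=O)OC(C)(C)C
Why: Schotten–Baumann-type N-acylation with a reactive acid chloride, made under neutral conditions that spare the tert-butyl ester, should overcome the hindrance of the α-tertiary amine as the pyridine base liberates it, and any enol ester formed on the acidic triketone is cleaved by the methanol quench.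

Step 15
Reactants: 25 sorbicillactone A tert-butyl ester
Product: 26 sorbicillactone A
Conditions: CF3CO2H/CH2Cl2 (1:2), 0 °C → rt
Reagents that add atoms: none
Why: Acid-mediated tert-butyl ester cleavage by loss of isobutene unmasks the carboxylic acid without the nucleophiles or bases that the lactone and the triketone would not tolerate.

Compound list
1 | (S)-(+)-carvone | CC1=CC[C@@H](CC1=O)C(C)=C | starting material
2 | (5S)-5-(1-hydroperoxy-1-methoxyethyl)-2-methylcyclohex-2-en-1-one (not isolated; mixture at the peroxy carbon) | CC1=CC[C@@H](CC1=O)C(C)(OC)OO | intermediate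
3 | peracetate of 2 (not isolated) | CC1=CC[C@@H](CC1=O)C(C)(OC)OOC(C)=O | intermediate
4 | (S)-5-acetoxy-2-methylcyclohex-2-en-1-one | CC1=CC[C@@H](CC1=O)OC(C)=O | intermediate
5 | (S)-5-hydroxy-2-methylcyclohex-2-en-1-one | CC1=CC[C@@H](CC1=O)O | intermediate
6 | (S)-5-(tert-butyldimethylsilyloxy)-2-methylcyclohex-2-en-1-one | CC1=CC[C@@H](CC1=O)O[Si](C)(C)C(C)(C)C | intermediate
7 | (1S,5S)-5-(tert-butyldimethylsilyloxy)-2-methylcyclohex-2-en-1-ol (cis) | O[C@@H]1C(C)=CC[C@H](O[Si](C)(C)C(C)(C)C)C1 | intermediate
8 | N-Boc-L-alanine | C[C@H](NC(=O)OC(C)(C)C)C(=O)O | starting material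
9 | (1R,5S)-5-(tert-butyldimethylsilyloxy)-2-methylcyclohex-2-en-1-yl N-Boc-L-alaninate (trans) | CC(C)(C)OC(=O)N[C@@H](C)C(=O)O[C@H]1C(C)=CC[C@H](O[Si](C)(C)C(C)(C)C)C1 | intermediate
10 | N,O-chelated divalent zinc ester enolate of 9 (not isolated) | CC(C)(C)OC(=O)N1[Zn]OC(O[C@H]2C(C)=CC[C@H](O[Si](C)(C)C(C)(C)C)C2)=C1C | intermediate
11 | (2S)-2-[(tert-butoxycarbonyl)amino]-2-[(1S,5R)-5-(tert-butyldimethylsilyloxy)-2-methylcyclohex-2-en-1-yl]propanoic acid | OC(=O)[C@@](C)(NC(=O)OC(C)(C)C)[C@@H]1C(C)=CC[C@@H](O[Si](C)(C)C(C)(C)C)C1 | intermediate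
12 | C7,C7a-epoxide of 11, oxygen anti to the amino acid side chain (not isolated) | OC(=O)[C@@](C)(NC(=O)OC(C)(C)C)[C@@H]1[C@@]2(C)O[C@H]2C[C@@H](O[Si](C)(C)C(C)(C)C)C1 | intermediate
13 | tert-butyl N-[(3S,3aR,5S,7S,7aS)-5-(tert-butyldimethylsilyloxy)-7-hydroxy-3,7a-dimethyl-2-oxooctahydro-1-benzofuran-3-yl]carbamate | O[C@H]1C[C@@H](O[Si](C)(C)C(C)(C)C)C[C@H]2[C@]1(C)OC(=O)[C@@]2(C)NC(=O)OC(C)(C)C | intermediate
14 | tert-butyl N-[(3S,3aR,5S,7S,7aS)-5,7-dihydroxy-3,7a-dimethyl-2-oxooctahydro-1-benzofuran-3-yl]carbamate | O[C@H]1C[C@@H](O)C[C@H]2[C@]1(C)OC(=O)[C@@]2(C)NC(=O)OC(C)(C)C | intermediate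
15 | tert-butyl N-[(3S,3aR,7aS)-3,7a-dimethyl-2,5,7-trioxooctahydro-1-benzofuran-3-yl]carbamate | O=C1CC(=O)C[C@H]2[C@]1(C)OC(=O)[C@@]2(C)NC(=O)OC(C)(C)C | intermediate
16 | iodomethane | CI | starting material
17 | tert-butyl N-[(3S,3aR,7aS)-7-hydroxy-3,6,7a-trimethyl-2,5-dioxo-2,3,3a,4,5,7a-hexahydro-1-benzofuran-3-yl]carbamate | C1C(=O)C(C)=C(O)[C@@]2(C)OC(=O)[C@@](C)(NC(=O)OC(C)(C)C)[C@@H]12 | intermediate
18 | (2E,4E)-hexa-2,4-dienal | C/C=C/C=C/C=O | starting material
19 | trilithium salt of 17: C7 enolate oxygen, carbamate nitrogen, C4/C5 enolate (not isolated) | [Li+].[Li+].[Li+].C1=C([O-])C(C)=C([O-])[C@@]2(C)OC(=O)[C@@](C)([N-]C(=O)OC(C)(C)C)[C@@H]12 | intermediate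
20 | C4 aldol adduct of 17 with 18 (mixture at C4 and the carbinol carbon) | C/C=C/C=C/C(O)C1C(=O)C(C)=C(O)[C@@]2(C)OC(=O)[C@@](C)(NC(=O)OC(C)(C)C)[C@@H]12 | intermediate
21 | N-Boc sorbyl triketone (target with Boc in place of the fumaroyl group) | C/C=C/C=C/C(O)=C1/C(=O)C(C)=C(O)[C@@]2(C)OC(=O)[C@@](C)(NC(=O)OC(C)(C)C)[C@@H]12 | intermediate
22 | C3 ammonium trifluoroacetate of the sorbyl triketone | C/C=C/C=C/C(O)=C1/C(=O)C(C)=C(O)[C@@]2(C)OC(=O)[C@@](C)([NH3+])[C@@H]12.[O-]C(=O)C(F)(F)F | intermediate
23 | fumaric acid mono-tert-butyl ester | OC(=O)/C=C/C(=O)OC(C)(C)C | starting material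
24 | tert-butyl (E)-4-chloro-4-oxobut-2-enoate (not isolated) | ClC(=O)/C=C/C(=O)OC(C)(C)C | intermediate
25 | sorbicillactone A tert-butyl ester | C/C=C/C=C/C(O)=C1/C(=O)C(C)=C(O)[C@@]2(C)OC(=O)[C@@](C)(NC(=O)/C=C/C(=O)OC(C)(C)C)[C@@H]12 | intermediate
26 | sorbicillactone A, (3S,3aR,7aS) core | C/C=C/C=C/C(O)=C1/C(=O)C(C)=C(O)[C@@]2(C)OC(=O)[C@@](C)(NC(=O)/C=C/C(=O)O)[C@@H]12 | target

Total step count: 15. Longest linear sequence: 15 steps (1 to 26); compounds 8, 16, 18 and 23 are bought and enter directly.

Steps most likely to fail

Step 6. The rearrangement may pass through the boat-like topology, which cyclohexenyl ester enolates often prefer when the carbon cis to the allylic oxygen carries only hydrogen; that would set C3 with the wrong configuration. The fully substituted enolate may also rearrange sluggishly. The fallback sets out from 7 and comes back at 14. Alcohol 7 is esterified under the Mitsunobu conditions of step 5 with N-Boc-glycine to the trans N-Boc-glycinate ester F1. The same chelate-enolate Claisen rearrangement, for which either topology is acceptable because the C3 centre is erased later, gives the C3-unmethylated amino acid F2. Epoxidation and lactonisation as in step 7 give the C3-unmethylated hydroxy lactone F3. Its C7 hydroxyl is capped (Et3SiCl, imidazole, 4-dimethylaminopyridine) to give the bis-silyl ether F4. The dianion of F4 (LiN(iPr)2, two equivalents, THF, −78 °C) is methylated with iodomethane on the convex face of the cis-fused bicyclic lactone enolate, syn to the C3a hydrogen and away from the carbocycle, which is the configuration the target needs at C3; this gives the C3-methylated bis-silyl ether F5. HF·pyridine then removes both silyl groups and delivers diol 14.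

Step 11. Formation of a triply charged lithium species may be incomplete or give an aggregated, unreactive anion, and the aldolate may revert or dehydrate under the basic conditions. The fallback sets out from 17 and comes back at 20; it replaces the polyanion by a neutral bis-silyl dienol ether and moves the C–C bond formation to Lewis-acidic conditions. Compound 17 is silylated on the enol oxygen (Me3SiCl, Et3N) to the trimethylsilyl enol ether F9; either enol oxygen may react and both isomers converge, and the C7–O isomer is the one listed. Deprotonation at C4 with LiN(iPr)2 in the presence of Me3SiCl then gives the 5,7-bis(trimethylsilyloxy) diene F10, in which the carbamate nitrogen is silylated as well. A vinylogous Mukaiyama aldol addition of F10 to 18 (BF3·OEt2, CH2Cl2, −78 °C) should take place at the terminal carbon C4, and mild acidic methanol work-up strips all silicon to give 20.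

Step 7. Facial selectivity of the epoxidation may be poor: hydrogen-bond delivery of the peracid by the carbamate N–H or the carboxylic acid could direct oxygen to the face syn to the side chain, and that epoxide cannot be opened by the tethered acid. The fallback sets out from 11 and comes back at 15; it closes the lactone first and brings in the C7 oxygen afterwards. Iodolactonisation of 11 (I2, NaHCO3, MeCN/H2O, 0 °C) can only be productive from the iodonium ion anti to the carboxylate, and should give the cis-fused iodolactone F6 with iodine at C7. Radical oxygenation of the C–I bond (Bu3SnH, air, toluene, then PPh3) gives 13 together with its C7 epimer F7. The C7 configuration is irrelevant, so the mixture is desilylated as in step 8 (14 and its C7 epimer F8) and oxidised as in step 9, where both epimers converge on dione 15.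

Further compounds
F1 | step 6 | (1R,5S)-5-(tert-butyldimethylsilyloxy)-2-methylcyclohex-2-en-1-yl N-(tert-butoxycarbonyl)glycinate | CC(C)(C)OC(=O)NCC(=O)O[C@H]1C(C)=CC[C@H](O[Si](C)(C)C(C)(C)C)C1
F2 | step 6 | 2-[(tert-butoxycarbonyl)amino]-2-[(1S,5R)-5-(tert-butyldimethylsilyloxy)-2-methylcyclohex-2-en-1-yl]acetic acid (C3 configuration left open) | OC(=O)C(NC(=O)OC(C)(C)C)[C@@H]1C(C)=CC[C@@H](O[Si](C)(C)C(C)(C)C)C1
F3 | step 6 | C3-unmethylated analogue of hydroxy lactone 13 | O[C@H]1C[C@@H](O[Si](C)(C)C(C)(C)C)C[C@H]2[C@]1(C)OC(=O)C2NC(=O)OC(C)(C)C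
F4 | step 6 | 7-O-triethylsilyl ether of F3 | CC[Si](CC)(CC)O[C@H]1C[C@@H](O[Si](C)(C)C(C)(C)C)C[C@H]2[C@]1(C)OC(=O)C2NC(=O)OC(C)(C)C
F5 | step 6 | 7-O-triethylsilyl ether of 13 (C3-methylated bis-silyl ether) | CC[Si](CC)(CC)O[C@H]1C[C@@H](O[Si](C)(C)C(C)(C)C)C[C@H]2[C@]1(C)OC(=O)[C@@]2(C)NC(=O)OC(C)(C)C
F6 | step 7 | cis-fused iodolactone, iodine at C7 trans to the lactone oxygen | I[C@H]1C[C@@H](O[Si](C)(C)C(C)(C)C)C[C@H]2[C@]1(C)OC(=O)[C@@]2(C)NC(=O)OC(C)(C)C
F7 | step 7 | C7 epimer of hydroxy lactone 13 | O[C@@H]1C[C@@H](O[Si](C)(C)C(C)(C)C)C[C@H]2[C@]1(C)OC(=O)[C@@]2(C)NC(=O)OC(C)(C)C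
F8 | step 7 | C7 epimer of diol 14 | O[C@@H]1C[C@@H](O)C[C@H]2[C@]1(C)OC(=O)[C@@]2(C)NC(=O)OC(C)(C)C
F9 | step 11 | 7-O-trimethylsilyl enol ether of 17 | C1C(=O)C(C)=C(O[Si](C)(C)C)[C@@]2(C)OC(=O)[C@@](C)(NC(=O)OC(C)(C)C)[C@@H]12
F10 | step 11 | 5,7-bis(trimethylsilyloxy) diene of 17 with N-trimethylsilyl carbamate | C1=C(O[Si](C)(C)C)C(C)=C(O[Si](C)(C)C)[C@@]2(C)OC(=O)[C@@](C)(N([Si](C)(C)C)C(=O)OC(C)(C)C)[C@@H]12
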